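**Retrosynthetic overview**
- C2–H: the single stereocentre is set last, by enantioselective 1,4-hydride addition to the fully substituted flavone. This dearomatises the benzopyranone ring C.
- C8–prenyl: phenolate C-alkylation at the only free ring-A carbon of the 6-pyronylflavone.
- Ring C: Friedel–Crafts acylation of 2-pyronylphloroglucinol with phenylpropioloyl chloride at either of its two equivalent CH positions. A 6-endo closure through the OH para to the pyrone follows.
- Aryl–pyrone bond (key step): direct C–H pyronylation of unprotected phloroglucinol by the pyrone iodonium ylide. It runs through a dearomatised cyclohexadienone and breaks the threefold symmetry, with no halide, boron or protecting group.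
- Ring order: pyrone (doubly deprotonated β-keto ester plus Weinreb amide, then lactonisation), then ring A bought as phloroglucinol, then ring C.

Assumption: C2 is (S) as read from the SMILES, the pyrone is handled as its 4-hydroxy-2-pyranone tautomer, and the aryl–pyrone axis (flanked only by oxygen substituents and not specified in the SMILES) is taken as freely rotating.

**Step 1**
Reactants: 1 methyl 3-oxopentanoate; 2 N-methoxy-N-methylpropanamide
Product: 4 6-ethyl-4-hydroxy-5-methyl-2H-pyran-2-one, via methyl 4-methyl-3,5-dioxoheptanoate 3 (not isolated)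
Conditions: lithium diisopropylamide (2.2 equiv), THF, −78 to 0 °C; 2, −78 to 0 °C; 1 M HCl; crude 3, DBU (1.2 equiv), toluene, 90 °C; 1 M HCl
Reagents that add atoms: none
Why: Weiler-type γ-acylation of doubly deprotonated 1 by a Weinreb amide (no over-addition and no proton quench by the product) gives the 3,5-dioxo ester, whose C5 enol lactonises onto the ester under DBU to the 4-hydroxy-2-pyranone; no stereocentre is formed.

**Step 2 (key step)**
Reactants: 4 6-ethyl-4-hydroxy-5-methyl-2H-pyran-2-one; 5 phloroglucinol (benzene-1,3,5-triol, anhydrous, 3 equiv)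
Product: 8 6-ethyl-4-hydroxy-5-methyl-3-(2,4,6-trihydroxyphenyl)-2H-pyran-2-one, via pyronyl(phenyl)iodonium ylide 6 (not isolated), via cyclohexadienone adduct 7 (not isolated)
Conditions: (diacetoxyiodo)benzene (1.0 equiv), CH2Cl2, rt, 2 h; strip acetic acid with toluene; 5, BF3·OEt2 (20 mol %), MeCN, 0 °C to rt
Reagents that add atoms: none
Why: Proposed new method: acid activation of the stabilised ylide 6 at oxygen makes its C3–I bond strongly electrophilic (iodobenzene is a hypernucleofuge), one of the three equivalent enol-like carbons of phloroglucinol (far more nucleophilic at C than at O under acid) displaces iodobenzene at C3 to give the dearomatised dienone 7, and tautomerisation restores ring A in 8, whose lower nucleophilicity and the excess of 5 suppress a second substitution; the closest known reaction types are the BF3-mediated arylation of phenyliodonium ylides of cyclic 1,3-dicarbonyl compounds with activated arenes and the Rh2(OAc)4-catalysed arylation of cyclic 2-diazo-1,3-dicarbonyl compounds; no stereocentre survives.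

**Step 3**
Reactants: 8 6-ethyl-4-hydroxy-5-methyl-3-(2,4,6-trihydroxyphenyl)-2H-pyran-2-one; 9 phenylpropiolic acid
Product: 12 6-(6-ethyl-4-hydroxy-5-methyl-2-oxo-2H-pyran-3-yl)-5,7-dihydroxy-2-phenyl-4H-chromen-4-one, via 3-phenylprop-2-ynoyl chloride 10 (not isolated), via aryl ynone 11 (not isolated)
Conditions: 9, (COCl)2, DMF (cat.), CH2Cl2, rt, evaporate; 8, AlCl3 (6 equiv), CH2Cl2–MeNO2, 0 °C to rt; ice/1 M HCl; Et2NH (3 equiv), DMF, 40 °C; 1 M HCl
Reagents that add atoms: none
Why: Friedel–Crafts acylation of a phloroglucinol with an arylpropioloyl chloride followed by 6-endo oxa-Michael closure to the flavone; the two free ring carbons of 8 are equivalent, so acylation needs no regiocontrol, and closure is expected through the hydroxyl para to the pyrone because the other ortho hydroxyl is flanked by the twisted pyrone and locked in the chelate with the new ketone, which places the pyrone at C6 and leaves C8–H; no stereocentre is formed.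

**Step 4**
Reactants: 12 6-(6-ethyl-4-hydroxy-5-methyl-2-oxo-2H-pyran-3-yl)-5,7-dihydroxy-2-phenyl-4H-chromen-4-one; 13 prenyl bromide (1-bromo-3-methylbut-2-ene)
Product: 14 6-(6-ethyl-4-hydroxy-5-methyl-2-oxo-2H-pyran-3-yl)-5,7-dihydroxy-8-(3-methylbut-2-en-1-yl)-2-phenyl-4H-chromen-4-one
Conditions: KOH (4 equiv), MeOH–H2O, 0 °C; 13 (1.5 equiv, slow addition), 0 °C to rt; 1 M HCl
Reagents that add atoms: none
Why: Phenolate C-prenylation (SN2 C-alkylation of a phloroglucinol-type polyanion in protic medium): C8 is the only unsubstituted ring-A carbon and is activated by both the 7- and 5-phenolates, the hydrogen-bonding solvent masks the oxygens, the weakly nucleophilic pyronate is shielded at C3 by the orthogonal aryl ring, and the achiral flavone has nothing for the base to epimerise; O-prenylation at O7 is the expected competing pathway and will limit the yield.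

**Step 5**
Reactants: 14 6-(6-ethyl-4-hydroxy-5-methyl-2-oxo-2H-pyran-3-yl)-5,7-dihydroxy-8-(3-methylbut-2-en-1-yl)-2-phenyl-4H-chromen-4-one
Product: 17 (2S)-6-(6-ethyl-4-hydroxy-5-methyl-2-oxo-2H-pyran-3-yl)-5,7-dihydroxy-8-(3-methylbut-2-en-1-yl)-2-phenyl-2,3-dihydro-4H-chromen-4-one, via tris-O-silyl flavone 15 (not isolated), via silyl enol ether 16 (not isolated)
Conditions: Cu(OAc)2·H2O (5 mol %), (S)-DTBM-SEGPHOS (5.5 mol %), (EtO)2MeSiH (8 equiv), toluene–THF, 0 °C to rt; then 1 M HCl, THF–MeOH, 0 °C, 30 min
Reagents that add atoms: none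
Why: Copper hydride-catalysed asymmetric conjugate reduction (1,4-hydrosilylation), the reaction type known for 2-substituted chromones: the silane first caps the three acidic OH groups (15), the ligated monovalent copper hydride then adds H to C2 of the β-aryloxy enone, which is the only trisubstituted and most electrophilic acceptor (the prenyl alkene is unactivated and the pyrone diene is tetrasubstituted and electron-rich), the chiral ligand pocket exposes the face that gives (2S) (sense inferred from β-substituted cyclic enones and to be confirmed by CD, with the antipodal ligand equally available), and the product is held as silyl enol ether 16 so that neither 1,2-reduction nor retro-oxa-Michael racemisation can occur before the cold acidic hydrolysis.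

**Compound list**
1 | methyl 3-oxopentanoate | CCC(=O)CC(=O)OC | starting material
2 | N-methoxy-N-methylpropanamide | CCC(=O)N(C)OC | starting material
3 | methyl 4-methyl-3,5-dioxoheptanoate (racemic, enolisable) | CCC(=O)C(C)C(=O)CC(=O)OC | intermediate
4 | 6-ethyl-4-hydroxy-5-methyl-2H-pyran-2-one | CCc1oc(=O)cc(O)c1C | intermediate
5 | phloroglucinol (benzene-1,3,5-triol) | Oc1cc(O)cc(O)c1 | starting material
6 | (6-ethyl-5-methyl-4-oxido-2-oxo-2H-pyran-3-yl)(phenyl)iodonium, the iodonium ylide | CCc1oc(=O)c([I+]c2ccccc2)c([O-])c1C | intermediate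
7 | 6-(6-ethyl-4-hydroxy-5-methyl-2-oxo-2H-pyran-3-yl)-3,5-dihydroxycyclohexa-2,4-dien-1-one (dearomatised adduct, racemic, transient) | O=C1C=C(O)C=C(O)C1c1c(O)c(C)c(CC)oc1=O | intermediate
8 | 6-ethyl-4-hydroxy-5-methyl-3-(2,4,6-trihydroxyphenyl)-2H-pyran-2-one | CCc1oc(=O)c(-c2c(O)cc(O)cc2O)c(O)c1C | intermediate
9 | phenylpropiolic acid | OC(=O)C#Cc1ccccc1 | starting material
10 | 3-phenylprop-2-ynoyl chloride | O=C(Cl)C#Cc1ccccc1 | intermediate
11 | 6-ethyl-4-hydroxy-5-methyl-3-[2,4,6-trihydroxy-3-(3-phenylprop-2-ynoyl)phenyl]-2H-pyran-2-one | CCc1oc(=O)c(-c2c(O)cc(O)c(C(=O)C#Cc3ccccc3)c2O)c(O)c1C | intermediate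
12 | 6-(6-ethyl-4-hydroxy-5-methyl-2-oxo-2H-pyran-3-yl)-5,7-dihydroxy-2-phenyl-4H-chromen-4-one | CCc1oc(=O)c(-c2c(O)cc3oc(-c4ccccc4)cc(=O)c3c2O)c(O)c1C | intermediate
13 | prenyl bromide (1-bromo-3-methylbut-2-ene) | CC(C)=CCBr | starting material
14 | 6-(6-ethyl-4-hydroxy-5-methyl-2-oxo-2H-pyran-3-yl)-5,7-dihydroxy-8-(3-methylbut-2-en-1-yl)-2-phenyl-4H-chromen-4-one | CCc1oc(=O)c(-c2c(O)c(CC=C(C)C)c3oc(-c4ccccc4)cc(=O)c3c2O)c(O)c1C | intermediate
15 | 14 with its 5-O, 7-O and pyrone 4-O each carrying a diethoxy(methyl)silyl group | CCc1oc(=O)c(-c2c(O[Si](C)(OCC)OCC)c(CC=C(C)C)c3oc(-c4ccccc4)cc(=O)c3c2O[Si](C)(OCC)OCC)c(O[Si](C)(OCC)OCC)c1C | intermediate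
16 | (2S)-2-phenyl-2H-chromene silyl enol ether: 4-O, 5-O, 7-O and pyrone 4-O all diethoxy(methyl)silylated, 8-prenyl, 6-pyronyl | CCc1oc(=O)c(-c2c(O[Si](C)(OCC)OCC)c(CC=C(C)C)c3c(c2O[Si](C)(OCC)OCC)C(O[Si](C)(OCC)OCC)=C[C@@H](c2ccccc2)O3)c(O[Si](C)(OCC)OCC)c1C | intermediate
17 | (2S)-6-(6-ethyl-4-hydroxy-5-methyl-2-oxo-2H-pyran-3-yl)-5,7-dihydroxy-8-(3-methylbut-2-en-1-yl)-2-phenyl-2,3-dihydro-4H-chromen-4-one | CCc1oc(=O)c(-c2c(O)c(CC=C(C)C)c3c(c2O)C(=O)C[C@@H](c2ccccc2)O3)c(O)c1C | target

**Step count**
Total step count: 5, with no protecting-group steps.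
Longest linear sequence: 5 (1 → 4 → 8 → 12 → 14 → 17).

**Three steps most likely to fail**

Step 2. The risks are O-attack of the phenol, acetoxylation at C3, phenyl transfer or double substitution. The fallback sets out from 4 and comes back at 8. It reverses the polarity, so that the pyrone becomes the nucleophile and the arene arrives as an aryllead electrophile. 1,3,5-Trimethoxybenzene is plumbated with Pb(OAc)4 (CHCl3, rt) to (2,4,6-trimethoxyphenyl)lead triacetate F1. This arylates C3 of 4 by ligand coupling (pyridine, CHCl3, 60 °C, Pinhey arylation) to 6-ethyl-4-hydroxy-5-methyl-3-(2,4,6-trimethoxyphenyl)-2H-pyran-2-one F2. BBr3 (CH2Cl2, −78 to 0 °C) then frees the three phenols and gives 8.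

Step 3. AlCl3 may favour conjugate addition over acylation, or may cause dehydrative furan closure between the pyrone 4-OH and a flanking phenol. Closure through the hindered hydroxyl would misplace the pyrone, so the regiochemistry should be checked by HMBC from the chelated 5-OH. The fallback sets out from 8 and comes back at 12, and it avoids any Lewis acid. N-Iodosuccinimide (1 equiv, MeCN, 0 °C) iodinates one of the two equivalent ring carbons to 6-ethyl-4-hydroxy-5-methyl-3-(2,4,6-trihydroxy-3-iodophenyl)-2H-pyran-2-one F3. Carbonylative Sonogashira coupling with phenylacetylene (PdCl2(PPh3)2, CO 1 atm, Et2NH, 50 °C) builds ynone 11, and the amine closes it to 12 in the same flask.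

Step 5. The acceptor is a hindered, electron-rich vinylogous ester, so conversion or ee may be low. The fallback sets out from 14 and comes back at 17. It replaces asymmetric induction by racemic reduction followed by kinetic resolution. An achiral catalyst (Cu(OAc)2·H2O with 1,2-bis(diphenylphosphino)benzene, and (EtO)2MeSiH) takes 14 through 15 to the racemic silyl enol ether F4. Cold acid hydrolysis then gives the racemic flavanone F5. Asymmetric transfer hydrogenation (RuCl(p-cymene)[(R,R)-TsDPEN], HCO2H–Et3N 5:2, EtOAc, rt) reduces the (2R) ketone to the cis-(2R,4R)-flavan-4-ol F6. The (2S) ketone 17 is left unreacted and is separated by chromatography (at most 50 %).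

**Further compounds**
F1 | step 2 | (2,4,6-trimethoxyphenyl)lead triacetate | COc1cc(OC)c([Pb](OC(C)=O)(OC(C)=O)OC(C)=O)c(OC)c1
F2 | step 2 | 6-ethyl-4-hydroxy-5-methyl-3-(2,4,6-trimethoxyphenyl)-2H-pyran-2-one | CCc1oc(=O)c(-c2c(OC)cc(OC)cc2OC)c(O)c1C
F3 | step 3 | 6-ethyl-4-hydroxy-5-methyl-3-(2,4,6-trihydroxy-3-iodophenyl)-2H-pyran-2-one | CCc1oc(=O)c(-c2c(O)cc(O)c(I)c2O)c(O)c1C
F4 | step 5 | racemic silyl enol ether (racemic form of 16) | CCc1oc(=O)c(-c2c(O[Si](C)(OCC)OCC)c(CC=C(C)C)c3c(c2O[Si](C)(OCC)OCC)C(O[Si](C)(OCC)OCC)=CC(c2ccccc2)O3)c(O[Si](C)(OCC)OCC)c1C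
F5 | step 5 | racemic flavanone (racemic form of 17) | CCc1oc(=O)c(-c2c(O)c(CC=C(C)C)c3c(c2O)C(=O)CC(c2ccccc2)O3)c(O)c1C
F6 | step 5 | cis-(2R,4R)-flavan-4-ol: 6-ethyl-4-hydroxy-5-methyl-3-[(2R,4R)-4,5,7-trihydroxy-8-(3-methylbut-2-en-1-yl)-2-phenyl-3,4-dihydro-2H-chromen-6-yl]-2H-pyran-2-one | CCc1oc(=O)c(-c2c(O)c(CC=C(C)C)c3c(c2O)[C@H](O)C[C@H](c2ccccc2)O3)c(O)c1C
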